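With the carbocycle numbered from the methyl-substituted alkene carbon (C1) through the isopropyl carbon C4, the ester carbon C5 and the carbinol carbon C7 round to C10, the route is built on disconnecting C8–C9. This bond sits between the quaternary C7 and the CH2 group C10, away from the C1=C2–C3=C4 diene, so ring-closing metathesis can join a vinyl and an allyl terminus there, forming the ten-membered ring and its only 1,2-disubstituted alkene in one operation; diimide then removes that alkene selectively. The metathesis substrate is an open-chain (6Z,8E)-tetraene already bearing both stereocentres, the free tertiary vinyl carbinol and the 4-hydroxybenzoate on C5.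

Key step: step 9

Remark: ring locants are those defined above; open-chain intermediates carry their own chain locants (chain C3 and C5 become ring C7 and C5).
Assumption: the enol borinate made from (+)-Ipc2BCl attacks the Si face of the enal, which gives the 5S carbinol; if the sense proved opposite, the antipodal reagent would be used.
Assumption: the new C8=C9 alkene of 18 is drawn Z; either geometry serves, since step 10 saturates it.

Step 1
Reactants: 1 prop-2-yn-1-ol (propargyl alcohol)
Product: 3 (Z)-3-iodo-2-isopropylprop-2-en-1-ol, via magnesium chelate 2 (not isolated)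
Conditions: i-PrMgCl (2.5 equiv), CuI (10 mol%), THF, −10 °C → rt; then I2, −78 → 0 °C
Reagents that add atoms: isopropylmagnesium chloride, CC(C)[Mg]Cl; iodine, II
Why: Copper-catalysed anti-carbomagnesiation of the propargylic alkoxide (Duboudin-type) puts isopropyl on the internal alkyne carbon and magnesium on the terminal carbon cis to the CH2O group in a five-membered chelate, and iodinolysis of that C–Mg bond with retention fixes the Z geometry needed for C3=C4.

Step 2
Reactants: 3 (Z)-3-iodo-2-isopropylprop-2-en-1-ol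
Product: 4 (Z)-3-iodo-2-isopropylprop-2-enal
Conditions: MnO2 (activated, excess), CH2Cl2, rt, dark; filtered and used at once
Reagents that add atoms: none
Why: Activated MnO2 oxidises the primary allylic alcohol under neutral heterogeneous conditions that leave the alkenyl iodide and its geometry alone (allylic oxidation); carrying the aldehyde forward at the iodide stage avoids a (2Z)-dienal, which as a 1-oxatriene could scramble the future C1=C2 geometry by reversible 6π-electrocyclisation.

Step 3
Reactants: 4 (Z)-3-iodo-2-isopropylprop-2-enal; 5 4-(trimethylsilyl)but-3-yn-2-one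
Product: 8 (5S,6Z)-5-hydroxy-7-iodo-6-isopropyl-1-(trimethylsilyl)hept-6-en-1-yn-3-one, via enol borinate 6 (not isolated), via boron aldolate 7 (not isolated)
Conditions: 5, (+)-Ipc2BCl, Et3N, Et2O, −78 → 0 °C; then 4, −78 → −20 °C; H2O2, MeOH, pH 7 buffer, 0 °C
Reagents that add atoms: none
Why: Paterson-type boron aldol in which the enol diisopinocampheylborinate 6 adds to the enal through a cyclic six-membered transition state, the isopinocampheyl ligands directing attack to the Si face of the aldehyde so that C5 is set as S under reagent control, and oxidative work-up frees the β-hydroxy ynone.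

Step 4
Reactants: 8 (5S,6Z)-5-hydroxy-7-iodo-6-isopropyl-1-(trimethylsilyl)hept-6-en-1-yn-3-one
Product: 9 (3R,5S,6Z)-7-iodo-6-isopropyl-3-methyl-1-(trimethylsilyl)hept-6-en-1-yne-3,5-diol
Conditions: MeMgBr (3.5 equiv), CH2Cl2/Et2O, −78 °C; aq. NH4Cl
Reagents that add atoms: methylmagnesium bromide, C[Mg]Br
Why: Chelation-controlled Grignard addition (Cram–Reetz 1,3-induction): the first equivalent forms the magnesium alkoxide of the C5 hydroxyl, which ties the ynone carbonyl into a six-membered half-chair with the iodoalkenyl group equatorial, and methyl then adds axially in 1,2-fashion so that the new tertiary hydroxyl lies syn to the C5 oxygen (3R).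

Step 5
Reactants: 9 (3R,5S,6Z)-7-iodo-6-isopropyl-3-methyl-1-(trimethylsilyl)hept-6-en-1-yne-3,5-diol; 10 pent-1-en-4-yne
Product: 12 (3R,5S,6Z,8E)-6-isopropyl-3,9-dimethyl-1-(trimethylsilyl)dodeca-6,8,11-trien-1-yne-3,5-diol, via alkenylalane 11 (not isolated)
Conditions: 10 (2.2 equiv), Me3Al (4.5 equiv), Cp2ZrCl2 (0.4 equiv), CH2Cl2, 0 °C → rt; then 9, ZnCl2, Pd(PPh3)4 (5 mol%), THF, rt
Reagents that add atoms: trimethylaluminium, C[Al](C)C
Why: Zirconium-catalysed syn-methylalumination of the terminal alkyne (Negishi carboalumination) gives the E-alkenylalane 11 regioselectively, and its palladium-catalysed cross-coupling with the Z-alkenyl iodide (Negishi coupling, zinc chloride as transmetallation shuttle) proceeds with retention at both partners to give the 6Z,8E-diene, while the two hydroxyls ride as aluminium alkoxides and the silylalkyne is inert at room temperature.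

Step 6
Reactants: 12 (3R,5S,6Z,8E)-6-isopropyl-3,9-dimethyl-1-(trimethylsilyl)dodeca-6,8,11-trien-1-yne-3,5-diol; 13 4-acetoxybenzoic acid
Product: 15 (3R,5S,6Z,8E)-3-hydroxy-6-isopropyl-3,9-dimethyl-1-(trimethylsilyl)dodeca-6,8,11-trien-1-yn-5-yl 4-acetoxybenzoate, via acid chloride 14 (not isolated)
Conditions: 13, (COCl)2, DMF (cat.), CH2Cl2, rt, evaporated; then 12, Et3N, DMAP (0.2 equiv), CH2Cl2, 0 °C → rt
Reagents that add atoms: none
Why: The acid chloride made in the flask acylates the secondary C5 hydroxyl under DMAP catalysis (nucleophilic acyl substitution) while the tertiary propargylic hydroxyl is too hindered to react, and the C5 configuration is untouched because its C–O bond is not broken.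

Step 7
Reactants: 15 (3R,5S,6Z,8E)-3-hydroxy-6-isopropyl-3,9-dimethyl-1-(trimethylsilyl)dodeca-6,8,11-trien-1-yn-5-yl 4-acetoxybenzoate
Product: 16 (3R,5S,6Z,8E)-3-hydroxy-6-isopropyl-3,9-dimethyldodeca-6,8,11-trien-1-yn-5-yl 4-hydroxybenzoate
Conditions: K2CO3 (2 equiv), MeOH, 0 °C → rt; aq. NH4Cl
Reagents that add atoms: none
Why: Base-mediated methanolysis cleaves the C(sp)–Si bond and the aryl acetate in one operation (protodesilylation and transesterification), and the phenoxide so formed deactivates the para ester carbonyl, so the hindered secondary benzoate survives.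

Step 8
Reactants: 16 (3R,5S,6Z,8E)-3-hydroxy-6-isopropyl-3,9-dimethyldodeca-6,8,11-trien-1-yn-5-yl 4-hydroxybenzoate
Product: 17 (3R,5S,6Z,8E)-3-hydroxy-6-isopropyl-3,9-dimethyldodeca-1,6,8,11-tetraen-5-yl 4-hydroxybenzoate
Conditions: H2 (1 atm), Pd/CaCO3–Pb(OAc)2 (Lindlar catalyst), quinoline, EtOAc, rt, stopped after 1 equiv H2
Reagents that add atoms: none
Why: Lindlar semi-hydrogenation stops at the alkene because the alkyne binds far more strongly to lead-poisoned palladium than any alkene, so the new vinyl group, the allyl terminus and the hindered diene are spared, as in the classical conversion of ethynyl carbinols into vinyl carbinols.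

Step 9
Reactants: 17 (3R,5S,6Z,8E)-3-hydroxy-6-isopropyl-3,9-dimethyldodeca-1,6,8,11-tetraen-5-yl 4-hydroxybenzoate
Product: 18 (1E,3Z,5S,7R,8Z)-7-hydroxy-4-isopropyl-1,7-dimethylcyclodeca-1,3,8-trien-5-yl 4-hydroxybenzoate
Conditions: second-generation Grubbs catalyst RuCl2(=CHPh)(H2IMes)(PCy3) (10 mol%, two portions), 1,4-benzoquinone (20 mol%), toluene (degassed, 1 mM), 60 °C, Ar sparge
Reagents that add atoms: none
Why: The ruthenium benzylidene first exchanges onto the unhindered allyl terminus, the new alkylidene undergoes [2+2] cycloaddition with the vinyl group on C7, and cycloreversion of the ruthenacyclobutane releases the C8=C9 alkene while the methylidene left behind carries the chain and ethene is purged (Chauvin mechanism). The closest known reaction type is ring-closing olefin metathesis of hydroxyl-bearing α,ω-dienes to medium-ring carbocycles with N-heterocyclic-carbene ruthenium catalysts. The one ring formed is the ten-membered carbocycle, closed by joining the two monosubstituted alkene termini (future C8 and C9) with loss of their CH2 ends. No stereocentre is created; C5 and C7 are spectators and the geometry of the new alkene, expected Z, is of no consequence because step 10 saturates it. The step needs cyclisation to beat oligomerisation, which the 1 mM dilution, the turn imposed by the Z-alkene C3=C4 and the quaternary C7 favour, and it needs the diene to stay out of the metathesis, which its two trisubstituted alkenes secure. The short-ring escapes are blocked by the substrate: a five-membered ring from the allyl end would have to contain the E-alkene C1=C2, and one from the vinyl end would require bond formation at the fully substituted C4 flanked by isopropyl and the acyloxy carbon, while benzoquinone checks ruthenium-hydride migration of the skipped diene.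

Step 10
Reactants: 18 (1E,3Z,5S,7R,8Z)-7-hydroxy-4-isopropyl-1,7-dimethylcyclodeca-1,3,8-trien-5-yl 4-hydroxybenzoate
Product: 19 (1E,3Z,5S,7S)-7-hydroxy-4-isopropyl-1,7-dimethylcyclodeca-1,3-dien-5-yl 4-hydroxybenzoate (CNP0130127.1)
Conditions: 2-nitrobenzenesulfonyl hydrazide (excess, in portions), Et3N, CH2Cl2, rt
Reagents that add atoms: none
Why: Diimide released at room temperature from the sulfonyl hydrazide transfers two hydrogens suprafacially in a concerted six-centre step and is strongly retarded by substitution (diimide reduction), so the single 1,2-disubstituted alkene C8=C9 is saturated while the two trisubstituted diene alkenes, the ester and the phenol are untouched; no stereocentre is formed and C7 merely changes descriptor from R to S.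

Compound list
1 | prop-2-yn-1-ol (propargyl alcohol) | C#CCO | starting material
2 | 4-isopropyl-2,5-dihydro-1,2-oxamagnesole (chelated Z-alkenylmagnesium alkoxide) | CC(C)C1=C[Mg]OC1 | intermediate (not isolated)
3 | (Z)-3-iodo-2-isopropylprop-2-en-1-ol | I\C=C(\C(C)C)CO | intermediate
4 | (Z)-3-iodo-2-isopropylprop-2-enal | I\C=C(\C(C)C)C=O | intermediate
5 | 4-(trimethylsilyl)but-3-yn-2-one | CC(=O)C#C[Si](C)(C)C | starting material
6 | 4-(trimethylsilyl)but-1-en-3-yn-2-yl bis[(+)-isopinocampheyl]borinate | C=C(OB([C@H]1C[C@H]2C[C@@H]([C@@H]1C)C2(C)C)[C@H]1C[C@H]2C[C@@H]([C@@H]1C)C2(C)C)C#C[Si](C)(C)C | intermediate (not isolated)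
7 | bis[(+)-isopinocampheyl]boron aldolate of 8 (boron on the C5 oxygen) | I\C=C(\C(C)C)[C@@H](OB([C@H]1C[C@H]2C[C@@H]([C@@H]1C)C2(C)C)[C@H]1C[C@H]2C[C@@H]([C@@H]1C)C2(C)C)CC(=O)C#C[Si](C)(C)C | intermediate (not isolated)
8 | (5S,6Z)-5-hydroxy-7-iodo-6-isopropyl-1-(trimethylsilyl)hept-6-en-1-yn-3-one | I\C=C(\C(C)C)[C@@H](O)CC(=O)C#C[Si](C)(C)C | intermediate
9 | (3R,5S,6Z)-7-iodo-6-isopropyl-3-methyl-1-(trimethylsilyl)hept-6-en-1-yne-3,5-diol | I\C=C(\C(C)C)[C@@H](O)C[C@@](C)(O)C#C[Si](C)(C)C | intermediate
10 | pent-1-en-4-yne | C=CCC#C | starting material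
11 | (E)-dimethyl(2-methylpenta-1,4-dien-1-yl)alane | C=CC/C(C)=C/[Al](C)C | intermediate (not isolated)
12 | (3R,5S,6Z,8E)-6-isopropyl-3,9-dimethyl-1-(trimethylsilyl)dodeca-6,8,11-trien-1-yne-3,5-diol | C=CC\C(C)=C\C=C(\C(C)C)[C@@H](O)C[C@@](C)(O)C#C[Si](C)(C)C | intermediate
13 | 4-acetoxybenzoic acid | CC(=O)Oc1ccc(cc1)C(=O)O | starting material
14 | 4-acetoxybenzoyl chloride | CC(=O)Oc1ccc(cc1)C(=O)Cl | intermediate (not isolated)
15 | (3R,5S,6Z,8E)-3-hydroxy-6-isopropyl-3,9-dimethyl-1-(trimethylsilyl)dodeca-6,8,11-trien-1-yn-5-yl 4-acetoxybenzoate | C=CC\C(C)=C\C=C(\C(C)C)[C@@H](OC(=O)c1ccc(OC(C)=O)cc1)C[C@@](C)(O)C#C[Si](C)(C)C | intermediate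
16 | (3R,5S,6Z,8E)-3-hydroxy-6-isopropyl-3,9-dimethyldodeca-6,8,11-trien-1-yn-5-yl 4-hydroxybenzoate | C=CC\C(C)=C\C=C(\C(C)C)[C@@H](OC(=O)c1ccc(O)cc1)C[C@@](C)(O)C#C | intermediate
17 | (3R,5S,6Z,8E)-3-hydroxy-6-isopropyl-3,9-dimethyldodeca-1,6,8,11-tetraen-5-yl 4-hydroxybenzoate | C=CC\C(C)=C\C=C(\C(C)C)[C@@H](OC(=O)c1ccc(O)cc1)C[C@@](C)(O)C=C | intermediate
18 | (1E,3Z,5S,7R,8Z)-7-hydroxy-4-isopropyl-1,7-dimethylcyclodeca-1,3,8-trien-5-yl 4-hydroxybenzoate | C/C1=C\C=C(\C(C)C)[C@@H](OC(=O)c2ccc(O)cc2)C[C@@](C)(O)/C=C\C1 | intermediate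
19 | (1E,3Z,5S,7S)-7-hydroxy-4-isopropyl-1,7-dimethylcyclodeca-1,3-dien-5-yl 4-hydroxybenzoate | C/C1=C\C=C(\C(C)C)[C@@H](OC(=O)c2ccc(O)cc2)C[C@@](C)(O)CCC1 | target

Total steps: 10. Longest linear sequence: 10 steps (1 → 3 → 4 → 8 → 9 → 12 → 15 → 16 → 17 → 18 → 19); 5, 10 and 13 enter as purchased materials.

Steps most likely to fail

Step 9 (ring-closing metathesis). What may go wrong: intermolecular metathesis and catalyst decay may outpace closure of the strained triene ring, or a carbene residing on the vinyl end may close a five-membered ring onto C4. The fallback sets out from 4 and returns to the route at 19. The ring is closed at the diene bond C2–C3 by an irreversible palladium-catalysed coupling, with C8–C9 already saturated. The aldol of step 3 is run with purchased hept-6-yn-2-one (CC(=O)CCCC#C, enolised on the methyl side) to give (8S,9Z)-8-hydroxy-10-iodo-9-isopropyldec-9-en-1-yn-6-one F11. Chelation-controlled MeMgBr addition as in step 4 gives (6S,8S,9Z)-10-iodo-9-isopropyl-6-methyldec-9-en-1-yne-6,8-diol F12. Methylalumination of the terminal alkyne (Me3Al, Cp2ZrCl2, CH2Cl2) gives the E-alkenylalane F13. This is diluted and coupled with the Z-alkenyl iodide in the same molecule (Pd(PPh3)4, ZnCl2, THF, high dilution) to give (1E,3Z,5S,7S)-4-isopropyl-1,7-dimethylcyclodeca-1,3-diene-5,7-diol F14. Acylation of the secondary hydroxyl with 14 as in step 6 gives the 4-acetoxybenzoate F15, and methanolysis of the aryl acetate (K2CO3, MeOH, 0 °C) gives 19.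

Step 4 (methyl addition). What may go wrong: the magnesium chelate may form incompletely, or methyl may attack an open conformer, so that facial selectivity at the ketone is poor and the C7 epimer accompanies 9. The fallback sets out from 4 and returns to the route at 17. C7 is installed under reagent control by Sharpless epoxidation instead of by induction from C5.
- The (+)-Ipc2BCl aldol of step 3 is run with acetone to give (4S,5Z)-4-hydroxy-6-iodo-5-isopropylhex-5-en-2-one F1, which is silylated (TBSOTf, 2,6-lutidine) to its tert-butyldimethylsilyl ether F2.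
- Horner–Wadsworth–Emmons olefination (triethyl phosphonoacetate, NaH, THF; the E isomer is separated) gives ethyl (2E,5S,6Z)-5-(tert-butyldimethylsilyloxy)-7-iodo-6-isopropyl-3-methylhepta-2,6-dienoate F3, and i-Bu2AlH reduction gives the allylic alcohol F4.
- Sharpless asymmetric epoxidation (Ti(OiPr)4, D-(−)-diethyl tartrate, t-BuOOH, 4 Å sieves, −20 °C) gives the (2R,3R)-epoxy alcohol F5.
- Iodination (I2, PPh3, imidazole) gives the epoxy iodide F6, and reductive opening with Zn dust in ethanol gives the tertiary vinyl carbinol (3R,5S,6Z)-5-(tert-butyldimethylsilyloxy)-7-iodo-6-isopropyl-3-methylhepta-1,6-dien-3-ol F7.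
- Negishi coupling with alane 11 as in step 5 gives the tetraene silyl ether F8, and TBAF gives the diol F9.
- Acylation with 14 as in step 6 gives the 4-acetoxybenzoate F10, and methanolysis of the aryl acetate (K2CO3, MeOH, 0 °C) gives 17.

Step 10 (selective reduction). What may go wrong: diimide may also attack the diene alkenes (over-reduction), or conversion may stall at the hindered C8=C9 alkene next to the quaternary carbon. The fallback sets out from 18 and returns to the route at 19. It is a hydroxyl-directed homogeneous hydrogenation with [Ir(cod)(PCy3)(py)]PF6 (low loading, H2 1 atm, CH2Cl2, 0 °C, stopped at one equivalent). The C7 hydroxyl binds the cationic iridium and delivers hydrogen to the adjacent C8=C9 alkene; no new compound is involved.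

Further compounds
F1 | step 4 | (4S,5Z)-4-hydroxy-6-iodo-5-isopropylhex-5-en-2-one | I\C=C(\C(C)C)[C@@H](O)CC(C)=O
F2 | step 4 | (4S,5Z)-4-(tert-butyldimethylsilyloxy)-6-iodo-5-isopropylhex-5-en-2-one | I\C=C(\C(C)C)[C@@H](O[Si](C)(C)C(C)(C)C)CC(C)=O
F3 | step 4 | ethyl (2E,5S,6Z)-5-(tert-butyldimethylsilyloxy)-7-iodo-6-isopropyl-3-methylhepta-2,6-dienoate | I\C=C(\C(C)C)[C@@H](O[Si](C)(C)C(C)(C)C)C/C(C)=C/C(=O)OCC
F4 | step 4 | (2E,5S,6Z)-5-(tert-butyldimethylsilyloxy)-7-iodo-6-isopropyl-3-methylhepta-2,6-dien-1-ol | I\C=C(\C(C)C)[C@@H](O[Si](C)(C)C(C)(C)C)C/C(C)=C/CO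
F5 | step 4 | [(2R,3R)-3-[(2S,3Z)-2-(tert-butyldimethylsilyloxy)-4-iodo-3-isopropylbut-3-en-1-yl]-3-methyloxiran-2-yl]methanol | I\C=C(\C(C)C)[C@@H](O[Si](C)(C)C(C)(C)C)C[C@@]1(C)O[C@@H]1CO
F6 | step 4 | epoxy iodide of F5 (CH2OH replaced by CH2I, same spatial arrangement) | I\C=C(\C(C)C)[C@@H](O[Si](C)(C)C(C)(C)C)C[C@@]1(C)O[C@@H]1CI
F7 | step 4 | (3R,5S,6Z)-5-(tert-butyldimethylsilyloxy)-7-iodo-6-isopropyl-3-methylhepta-1,6-dien-3-ol | I\C=C(\C(C)C)[C@@H](O[Si](C)(C)C(C)(C)C)C[C@@](C)(O)C=C
F8 | step 4 | (3R,5S,6Z,8E)-5-(tert-butyldimethylsilyloxy)-6-isopropyl-3,9-dimethyldodeca-1,6,8,11-tetraen-3-ol | C=CC\C(C)=C\C=C(\C(C)C)[C@@H](O[Si](C)(C)C(C)(C)C)C[C@@](C)(O)C=C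
F9 | step 4 | (3R,5S,6Z,8E)-6-isopropyl-3,9-dimethyldodeca-1,6,8,11-tetraene-3,5-diol | C=CC\C(C)=C\C=C(\C(C)C)[C@@H](O)C[C@@](C)(O)C=C
F10 | step 4 | (3R,5S,6Z,8E)-3-hydroxy-6-isopropyl-3,9-dimethyldodeca-1,6,8,11-tetraen-5-yl 4-acetoxybenzoate | C=CC\C(C)=C\C=C(\C(C)C)[C@@H](OC(=O)c1ccc(OC(C)=O)cc1)C[C@@](C)(O)C=C
F11 | step 9 | (8S,9Z)-8-hydroxy-10-iodo-9-isopropyldec-9-en-1-yn-6-one | I\C=C(\C(C)C)[C@@H](O)CC(=O)CCCC#C
F12 | step 9 | (6S,8S,9Z)-10-iodo-9-isopropyl-6-methyldec-9-en-1-yne-6,8-diol | I\C=C(\C(C)C)[C@@H](O)C[C@@](C)(O)CCCC#C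
F13 | step 9 | E-alkenyl(dimethyl)alane from F12 (hydroxyls drawn free, present as aluminium alkoxides) | I\C=C(\C(C)C)[C@@H](O)C[C@@](C)(O)CCC/C(C)=C/[Al](C)C
F14 | step 9 | (1E,3Z,5S,7S)-4-isopropyl-1,7-dimethylcyclodeca-1,3-diene-5,7-diol | C/C1=C\C=C(\C(C)C)[C@@H](O)C[C@@](C)(O)CCC1
F15 | step 9 | (1E,3Z,5S,7S)-7-hydroxy-4-isopropyl-1,7-dimethylcyclodeca-1,3-dien-5-yl 4-acetoxybenzoate | C/C1=C\C=C(\C(C)C)[C@@H](OC(=O)c2ccc(OC(C)=O)cc2)C[C@@](C)(O)CCC1
F0 | step 10 | none | none
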